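The target is cut back to (S)-6-hydroxytremetone, whose C2 isopropenyl group beside O1 of the dihydrofuran ring is read as what is left of the CMe2 carbon of a 2,2-dimethylchroman. Activating the C3 hydroxyl of enantiopure (R)-6-acetyl-7-hydroxy-2,2-dimethylchroman-3-ol makes O1 migrate from CMe2 to C3 with inversion. In one operation the pyran ring contracts to the dihydrofuran ring, the O1–C2 bond and the C2 stereocentre are set, and proton loss unveils the alkene. The chromanol comes from precocene 1 by acetylation, Jacobsen epoxidation, hydrogenolysis and demethylation; the trans C3 ester is installed last by quinone-methide C–H acyloxylation with (Z)-2-(acetoxymethyl)but-2-enoic acid.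

Key step: step 5

Remark: no structure needed correction; the target is the trans-(2R,3S) ester of the (Z)-acid (methyl cis to the ester carbonyl), C2 has the same spatial arrangement in 8 (S) and in the target (R) because only the priorities change when C3 gains oxygen, and the (R,R)-configured (salen)MnCl catalyst is assumed to give the (3R,4R)-epoxide, as is usual for 2,2-dimethylchromenes.

Step 1
Reactants: 1 precocene 1 (7-methoxy-2,2-dimethyl-2H-chromene); 2 acetyl chloride
Product: 3 encecalin [1-(7-methoxy-2,2-dimethyl-2H-chromen-6-yl)ethanone]
Conditions: AcCl (1.1 equiv), AlCl3 (1.2 equiv), CH2Cl2, −20 °C; cold aq. NaHCO3 quench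
Reagents that add atoms: acetyl chloride (compound 2), CC(=O)Cl
Why: Friedel–Crafts acylation should go at C6, the unhindered ring position that is para to O1 and ortho to the methoxy group, and the preformed acylium complex at low temperature should spare the acid-labile C3=C4 bond.

Step 2
Reactants: 3 encecalin
Product: 4 (3R,4R)-6-acetyl-3,4-epoxy-7-methoxy-2,2-dimethylchromane
Conditions: (R,R)-(salen)MnCl (trivalent manganese, 4 mol %), aq. NaOCl (pH 11.3), 4-phenylpyridine N-oxide (0.2 equiv), CH2Cl2, 0 °C
Reagents that add atoms: sodium hypochlorite, [Na+].[O-]Cl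
Why: Jacobsen–Katsuki epoxidation of a 2,2-dimethylchromene, the best substrate class for it (cis-disubstituted, aryl-conjugated, next to a quaternary carbon), should set C3 and C4 as R under catalyst control with the (R,R) complex [salen = N,N'-bis(3,5-di-tert-butylsalicylidene)-(1R,2R)-cyclohexane-1,2-diamine], while the basic buffered medium protects the para-alkoxybenzylic epoxide.

Step 3
Reactants: 4 (3R,4R)-6-acetyl-3,4-epoxy-7-methoxy-2,2-dimethylchromane
Product: 5 (R)-6-acetyl-7-methoxy-2,2-dimethylchroman-3-ol
Conditions: H2 (1 atm), 10% Pd/C, EtOAc, Et3N (trace), rt, stopped when 4 is consumed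
Reagents that add atoms: none
Why: Catalytic hydrogenolysis should cleave only the benzylic C4–O bond of the aryl epoxide (regioselective reductive epoxide opening), so the C3–O bond and its R configuration stay untouched, and the aryl ketone that a metal hydride would reduce is hydrogenated far more slowly.

Step 4
Reactants: 5 (R)-6-acetyl-7-methoxy-2,2-dimethylchroman-3-ol
Product: 6 (R)-6-acetyl-7-hydroxy-2,2-dimethylchroman-3-ol
Conditions: BCl3 (2.5 equiv), CH2Cl2, −78 → 0 °C; then H2O
Reagents that add atoms: none
Why: Chelation-controlled aryl methyl ether cleavage, in which boron bridges the acetyl oxygen and the ortho methoxy oxygen and chloride removes the methyl group, should leave the C3 carbinol as a borate that is hydrolysed on work-up, so the stereocentre is unaffected.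

Step 5
Reactants: 6 (R)-6-acetyl-7-hydroxy-2,2-dimethylchroman-3-ol
Product: 8 (S)-6-hydroxytremetone [1-((2S)-6-hydroxy-2-(prop-1-en-2-yl)-2,3-dihydro-1-benzofuran-5-yl)ethanone], via oxyphosphonium cation 7 (not isolated)
Conditions: PPh3 (1.5 equiv), DIAD (1.5 equiv), THF, 0 → 50 °C
Reagents that add atoms: none
Why: The PPh3/DIAD betaine, protonated by the chelated phenol, turns the C3 hydroxyl into an oxyphosphonium leaving group; in the half-chair with this group pseudo-equatorial the O1–C2 bond is antiperiplanar to C3–O, so O1 attacks C3 from the rear as Ph3PO departs, the O1–CMe2 bond breaks and the tertiary cation loses a methyl proton to the hydrazide or phenoxide base. The closest known reaction type is the dehydrative ring contraction of 2,2-dimethylchroman-3-ols on hydroxyl activation (1,2-aryloxy shift, related to ring-oxygen participation in pyranoside contractions), run here under Mitsunobu activation without an external nucleophile. The dihydrofuran ring is closed by 3-exo-tet attack of O1 on C3 to an O1-bridged oxiranium ion, whose opening at the quaternary carbon completes the shift from a six- to a five-membered ring. The new stereocentre, C2 of 8, is fixed by stereospecific inversion at the carbinol carbon, so R in 6 becomes S under substrate control. The step needs O1 migration to win over aryl, hydride and methyl shifts and over elimination towards C4, and proton loss to win over cation capture; this is secured by the CH2 group at C4 (no cation-stabilising oxygen), the gem-dimethyl carbon that lets O1–C2 cleavage end in a tertiary cation, the crowded carbinol that resists intermolecular substitution, and the absence of a nucleophilic counter-ion such as fluoride.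

Step 6
Reactants: 9 but-2-yn-1-ol
Product: 10 (Z)-2-(tributylstannyl)but-2-en-1-ol
Conditions: Bu3SnH (1.1 equiv), [Cp*RuCl]4 (1.5 mol %, divalent ruthenium, Cp* = pentamethylcyclopentadienyl), CH2Cl2, rt
Reagents that add atoms: tributyltin hydride, CCCC[SnH](CCCC)CCCC
Why: Ruthenium-catalysed trans-hydrostannation of a propargylic alcohol should place tin on the alkyne carbon next to the CH2OH group (hydroxyl-to-chloride hydrogen bonding) and deliver hydrogen anti, which puts methyl cis to tin, the geometry later needed for methyl cis to the carboxyl group.

Step 7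
Reactants: 10 (Z)-2-(tributylstannyl)but-2-en-1-ol
Product: 11 (Z)-2-iodobut-2-en-1-ol
Conditions: I2 (1.05 equiv), CH2Cl2, 0 °C
Reagents that add atoms: iodine, II
Why: Iododestannylation of an alkenylstannane is an electrophilic ipso substitution at the C–Sn bond and should proceed with retention of the double-bond geometry.

Step 8
Reactants: 11 (Z)-2-iodobut-2-en-1-ol
Product: 13 (Z)-2-(hydroxymethyl)but-2-enoic acid, via dilithio alkoxide 12 (not isolated)
Conditions: t-BuLi (3.1 equiv), Et2O, −78 °C; CO2 (g), −78 °C → rt; aq. HCl
Reagents that add atoms: carbon dioxide, O=C=O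
Why: Deprotonation of the hydroxyl group and iodine–lithium exchange should give a configurationally stable alkenyllithium alkoxide that is carboxylated with retention (halogen–metal exchange then carboxylation), so methyl ends up cis to the carboxyl group.

Step 9
Reactants: 13 (Z)-2-(hydroxymethyl)but-2-enoic acid
Product: 14 (Z)-2-(acetoxymethyl)but-2-enoic acid
Conditions: Ac2O (1.2 equiv), pyridine, CH2Cl2, 0 °C → rt; then H2O, rt; acidic work-up
Reagents that add atoms: acetic anhydride, CC(=O)OC(C)=O
Why: O-Acetylation of the primary allylic alcohol should be clean, the carboxyl group returning as the free acid after the aqueous quench, and the mild base at low temperature should not isomerise the (Z)-alkene.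

Step 10
Reactants: 8 (S)-6-hydroxytremetone; 14 (Z)-2-(acetoxymethyl)but-2-enoic acid
Product: 15 (2R,3S)-5-acetyl-6-hydroxy-2-(prop-1-en-2-yl)-2,3-dihydro-1-benzofuran-3-yl (2Z)-2-(acetoxymethyl)but-2-enoate (target)
Conditions: DDQ (1.2 equiv), 14 (4 equiv, excess recovered by base extraction), 4 Å MS, CH2Cl2, 0 °C → rt
Reagents that add atoms: none
Why: In this oxidative benzylic C–H acyloxylation DDQ should abstract hydride from C3 (para to the C6 hydroxyl, ortho to O1) to give the para-quinone methide, and the acid should add to its exocyclic carbon from the face opposite the C2 isopropenyl group, which sets C3 as S (trans) under substrate control and leaves C2 untouched.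

Compound list
1 | precocene 1 (7-methoxy-2,2-dimethyl-2H-chromene) | COc1ccc2C=CC(C)(C)Oc2c1 | starting material
2 | acetyl chloride | CC(=O)Cl | starting material
3 | encecalin, 1-(7-methoxy-2,2-dimethyl-2H-chromen-6-yl)ethanone | COc1cc2OC(C)(C)C=Cc2cc1C(C)=O | intermediate
4 | (3R,4R)-6-acetyl-3,4-epoxy-7-methoxy-2,2-dimethylchromane | COc1cc2OC(C)(C)[C@@H]3O[C@@H]3c2cc1C(C)=O | intermediate
5 | (R)-6-acetyl-7-methoxy-2,2-dimethylchroman-3-ol | COc1cc2OC(C)(C)[C@H](O)Cc2cc1C(C)=O | intermediate
6 | (R)-6-acetyl-7-hydroxy-2,2-dimethylchroman-3-ol | CC1(C)Oc2cc(O)c(C(C)=O)cc2C[C@H]1O | intermediate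
7 | (R)-(6-acetyl-7-hydroxy-2,2-dimethylchroman-3-yloxy)triphenylphosphonium cation | CC1(C)Oc2cc(O)c(C(C)=O)cc2C[C@H]1O[P+](c1ccccc1)(c1ccccc1)c1ccccc1 | intermediate (not isolated)
8 | (S)-6-hydroxytremetone, 1-[(2S)-6-hydroxy-2-(prop-1-en-2-yl)-2,3-dihydro-1-benzofuran-5-yl]ethanone | C=C(C)[C@@H]1Cc2cc(C(C)=O)c(O)cc2O1 | intermediate
9 | but-2-yn-1-ol | CC#CCO | starting material
10 | (Z)-2-(tributylstannyl)but-2-en-1-ol | C/C=C(\[Sn](CCCC)(CCCC)CCCC)CO | intermediate
11 | (Z)-2-iodobut-2-en-1-ol | C/C=C(\I)CO | intermediate
12 | lithium (Z)-2-lithiobut-2-en-1-olate | C/C=C(\[Li])CO[Li] | intermediate (not isolated)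
13 | (Z)-2-(hydroxymethyl)but-2-enoic acid | C/C=C(\C(=O)O)CO | intermediate
14 | (Z)-2-(acetoxymethyl)but-2-enoic acid | C/C=C(\C(=O)O)COC(C)=O | intermediate
15 | (2R,3S)-5-acetyl-6-hydroxy-2-(prop-1-en-2-yl)-2,3-dihydro-1-benzofuran-3-yl (2Z)-2-(acetoxymethyl)but-2-enoate | C=C(C)[C@H]1Oc2cc(O)c(C(C)=O)cc2[C@@H]1OC(=O)/C(=C\C)COC(C)=O | target

Total step count: 10. Longest linear sequence: 6 steps (steps 1–5 and 10); the acid branch (steps 6–9) joins in step 10.

Steps most likely to fail

Step 5 (ring contraction). O1 is a weak neighbouring group because its lone pair is drawn towards the para acetyl group. Displacement of the oxyphosphonium group may therefore be outrun by anti-elimination towards C4 or by O-alkylation through the free phenol, and the cation may be captured or re-close instead of losing a methyl proton. The fallback sets out from 5 and comes back at 8: the contraction is moved in front of the demethylation and run by sulfonate ionisation instead of redox dehydration. Methyl ether 5, which has no acidic phenol, would be treated with Tf2O and 2,6-di-tert-butyl-4-methylpyridine in CH2Cl2 at −78 → 0 °C. The resulting (R)-6-acetyl-7-methoxy-2,2-dimethylchroman-3-yl trifluoromethanesulfonate F1 should ionise in the flask with the same 1,2-shift of O1, the hindered base taking the methyl proton, to give (S)-6-methoxytremetone F2. Chelation-controlled demethylation of F2 (BCl3, CH2Cl2, −78 °C, short contact) would then return 8.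

Step 10 (C3 acyloxylation). After hydride abstraction the quinone methide may lose the C2 proton and aromatise to the benzofuran faster than the weakly nucleophilic acid adds, or the addition may show poor facial selectivity. The fallback sets out from 8 and comes back at 15: the C3–O bond is made with water and the ester bond by acylation. DDQ in wet 1,4-dioxane at rt should trap the quinone methide with the far more abundant and more nucleophilic water, giving 1-[(2R,3S)-3,6-dihydroxy-2-(prop-1-en-2-yl)-2,3-dihydro-1-benzofuran-5-yl]ethanone F3. This would be acylated at the secondary hydroxyl with acid 14 by Yamaguchi esterification (2,4,6-trichlorobenzoyl chloride, Et3N, then DMAP, toluene, 0 °C), the chelated phenol being the less reactive hydroxyl, to reach 15.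

Step 1 (acetylation). The Lewis acid and the hydrogen chloride formed may cause dimerisation or hydrochlorination of the electron-rich C3=C4 bond, or acylation at the alkene instead of the ring. The fallback sets out from 1 and comes back at 3. Vilsmeier–Haack formylation (POCl3, DMF, 0 °C → rt; aq. NaOAc), which needs no strong Lewis acid, should give 7-methoxy-2,2-dimethyl-2H-chromene-6-carbaldehyde F4. Addition of MeMgBr (THF, 0 °C) would give racemic 1-(7-methoxy-2,2-dimethyl-2H-chromen-6-yl)ethanol F5, and MnO2 (CH2Cl2, rt) would oxidise this benzylic alcohol to 3.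

Further compounds
F1 | step 5 | (R)-6-acetyl-7-methoxy-2,2-dimethylchroman-3-yl trifluoromethanesulfonate | COc1cc2OC(C)(C)[C@H](OS(=O)(=O)C(F)(F)F)Cc2cc1C(C)=O
F2 | step 5 | (S)-6-methoxytremetone, 1-[(2S)-6-methoxy-2-(prop-1-en-2-yl)-2,3-dihydro-1-benzofuran-5-yl]ethanone | C=C(C)[C@@H]1Cc2cc(C(C)=O)c(OC)cc2O1
F3 | step 10 | 1-[(2R,3S)-3,6-dihydroxy-2-(prop-1-en-2-yl)-2,3-dihydro-1-benzofuran-5-yl]ethanone | C=C(C)[C@H]1Oc2cc(O)c(C(C)=O)cc2[C@@H]1O
F4 | step 1 | 7-methoxy-2,2-dimethyl-2H-chromene-6-carbaldehyde | COc1cc2OC(C)(C)C=Cc2cc1C=O
F5 | step 1 | 1-(7-methoxy-2,2-dimethyl-2H-chromen-6-yl)ethanol (racemic) | COc1cc2OC(C)(C)C=Cc2cc1C(C)O
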